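If the catalyst in these flasks is taken to sit mainly as idle complex, the target made goes roughly as the square root of a turnover budget, and each recipe below is reckoned here from that budget.

    starting material + catalyst intermediate B → catalyst intermediate C (k1 = 380 L mol⁻¹ h⁻¹)
    catalyst intermediate D → free catalyst + target (k2 = 180 h⁻¹)
    coupling partner + free catalyst ⇌ catalyst intermediate A (K3 = 3.5 L mol⁻¹, k3 = 230 L mol⁻¹ h⁻¹)
    catalyst intermediate A ⇌ catalyst intermediate B (K4 = 1.3, k4 = 260 h⁻¹)
    catalyst intermediate C ⇌ by-product + catalyst intermediate D (K5 = 0.13 M, k5 = 56 h⁻¹)
    free catalyst + by-product ⇌ idle complex (K6 = 430 L mol⁻¹, k6 = 120 L mol⁻¹ h⁻¹)

the same everywhere: free catalyst 2.8 mM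
- red: starting material 0.14 M; coupling partner 0.560 M; a single well-mixed tank run continuously and read at steady state, 6.0 h in it on average
- green: starting material 0.14 M; coupling partner 0.560 M; a closed flask charged with all of it at once and left for 6.0 h; time 6.0 h
- blue: starting material 0.14 M; coupling partner 0.560 M (fed, over 4.80 h); a stirred flask in which coupling partner is dosed at a steady rate over 4.80 h without added volume, worked up at 6.0 h; time 6.0 h
- teal: starting material 0.14 M (fed, over 4.80 h); coupling partner 0.560 M; all but starting material at the start; starting material goes in evenly over 4.80 h, the run ends at 6.0 h; time 6.0 h

- by-product is meant together with its idle complex
- the stated concentrations are those of everything mixed, before any reaction; amounts are the same in each set-up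
- the feed brings no volume worth counting
- run time (green): 6.0 h

- the set-up with the highest amount of target at the outlet or at the end, in percent of the starting material put in ("none" if the first two lie within 2 percentage points) (red / green / blue / teal / none)
- amount of target at the outlet or at the end, in percent of the starting material put in, red
- amount of target at the outlet or at the end, in percent of the starting material put in, green
- amount of target at the outlet or at the end, in percent of the starting material put in, blue
- amount of target at the outlet or at the end, in percent of the starting material put in, teal

By-product inhibition is reckoned here by hand. With c(coupling partner) near 0.525 M and c(starting material) near 0.0980 M, the uptake of coupling partner, the change of intermediate A into B and the attack of starting material act in series. Together they give a round rate per unit of c(free catalyst) of 46.3 h⁻¹. Free catalyst with intermediates A and B makes a working pool of 5.23 times c(free catalyst), with uptake and the change of A into B taken as balanced; intermediates C and D are left out of this pool and of the round rate.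

The release time, the mean life of an idle complex before it falls apart, is 3.58 h. With the round rate held constant and c(by-product) taken equal to c(target), balancing catalyst bound against catalyst released and integrating the rate in closed form gives a rule: 430 L mol⁻¹ times c(target) squared over 2, plus the working pool times c(target), equals the budget. The budget is the round rate times the catalyst charged times the sum of run time and release time.

For green the budget is 1.24 M, which gives 46.3%.

In the red tank, outflow also removes idle complex, so the term becomes 269 L mol⁻¹ times c(target) squared, the budget has no release time added, and the reckoning for the outlet gives 32.1%.

Taking a dosed reagent at half its figure is a rough guess. It gives blue a budget of 0.621 M and 33.6%. Teal gets 0.817 M and 36.2%. This reckoning puts first green.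

The neighbour of green differs in one charge, 0.14 M of coupling partner. Its c(coupling partner) stands near 0.105 M, so its round rate is 9.25 h⁻¹, lower by a factor 5.01. Target sits under a root, so it should fall by a smaller factor, near 2.24, and the rule gives 21.4%.

The forecast names green, with red 32%, green 46%, blue 34% and teal 37%, on the ground that “the winner is the one that gets the most turnover before the catalyst is tied up”.

The simulation gives green first, with red 32.6%, green 46.2%, blue 34.5% and teal 37.0%. In green the release time 3.58 h is shorter than the run of 6.0 h, idle complex holds 85.3% of the catalyst at 6.00 h, and the rule at 3.00 h gives 37.1% against 37.1% in the flask. The neighbour with 0.14 M of coupling partner, reckoned at 21.4%, ended with 24.4% of target.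

(The numbers of this flask were drawn at random within sensible limits, and the outcome is calculated.)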